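## Retrosynthetic overview

1. The target comes from chelation-controlled ortho-O-demethylation of a 2,4-dimethoxybenzoate, itself made by B-alkyl Suzuki coupling of 5-bromoresorcinol with a terminal olefin.
2. The salicylate ester is not made by esterification. The C4–C5 bond of its undecenyl chain is formed, and its R stereocenter set, by nickel-catalysed enantioconvergent radical hydroalkylation of hepta-1,6-diene with the racemic 1-bromobutyl ester of the ring A acid.
3. The ring A acid comes from Vilsmeier formylation and Pinnick oxidation of the product of B-alkyl Suzuki coupling between 1-bromo-3,5-dimethoxybenzene and (R)-dodec-11-en-4-yl acetate.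
4. (R)-Dodec-11-en-4-yl acetate comes from the same radical enantioconvergent coupling, using butanal, acetyl bromide and octa-1,7-diene.
5. No ring is formed. Both benzene rings (ring A = salicylate, ring B = resorcinol) come intact from resorcinol through C–H borylation/bromination; one bromide serves ring A and, after demethylation, ring B.

Assumption: (S,S)-Ph-BOX, 2,2'-(propane-2,2-diyl)bis[(4S)-4-phenyl-4,5-dihydrooxazole], is taken as the ligand enantiomer that gives the R esters in steps 4 and 8; if the sense proves opposite, the mirror-image ligand is used with no other change.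

## Route

Step 1
Reactants: 1 resorcinol
Product: 2 1,3-dimethoxybenzene
Conditions: MeI (2.5 equiv), K2CO3 (3 equiv), acetone, reflux
Reagents that add atoms: iodomethane, CI
Why: Williamson ether synthesis; the phenoxides formed with K2CO3 are O-methylated by MeI.

Step 2
Reactants: 2 1,3-dimethoxybenzene
Product: 4 1-bromo-3,5-dimethoxybenzene, via aryl pinacol boronate 3 (not isolated)
Conditions: [Ir(cod)(OMe)]2 (1.5 mol %), 4,4'-di-tert-butyl-2,2'-bipyridine (3 mol %), B2pin2 (0.55 equiv), cyclohexane, 80 °C; then CuBr2 (3 equiv), MeOH/H2O 1:1, 80 °C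
Reagents that add atoms: CuBr2, Br[Cu]Br
Why: Iridium-catalysed C–H borylation is sterically governed and touches only the C5–H that has no ortho substituent, and CuBr2 then converts the C–B bond into C–Br (Hartwig one-pot meta-bromination of 1,3-disubstituted arenes).

Step 3
Reactants: 4 1-bromo-3,5-dimethoxybenzene
Product: 6 5-bromobenzene-1,3-diol, via aryloxydibromoborane 5 (not isolated)
Conditions: BBr3 (3 equiv), CH2Cl2, −78 °C → rt; then H2O
Reagents that add atoms: none
Why: BBr3 cleavage of aryl methyl ethers (Lewis acid-assisted demethylation) frees both phenols while the C–Br bond is inert.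

Step 4
Reactants: 7 butanal, 8 acetyl bromide, 9 octa-1,7-diene
Product: 11 (R)-dodec-11-en-4-yl acetate, via 1-bromobutyl acetate 10 (not isolated)
Conditions: 8 + 7, ZnBr2 (1 mol %), CH2Cl2, −10 °C → rt, concentrate; then NiBr2·glyme (10 mol %), (S,S)-Ph-BOX (12 mol %), 9 (5 equiv), (EtO)3SiH (2 equiv), K3PO4·H2O (2 equiv), DMA, 0 °C → rt
Reagents that add atoms: none
Why: Nickel hydride-catalysed enantioconvergent hydroalkylation, in which Ni–H adds anti-Markovnikov to one terminus of the diene (excess diene keeps it to one end), bromine abstraction from racemic 10 gives the α-acetoxybutyl radical, and its capture by the chiral alkylnickel species followed by reductive elimination forms the C4–C5 bond and sets the R acetate stereocenter under ligand control whatever the configuration of 10.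

Step 5
Reactants: 11 (R)-dodec-11-en-4-yl acetate, 4 1-bromo-3,5-dimethoxybenzene
Product: 13 (R)-12-(3,5-dimethoxyphenyl)dodecan-4-yl acetate, via B-alkyl-9-BBN 12 (not isolated)
Conditions: 9-BBN dimer (0.6 equiv), THF, 0 °C → rt; then 4, Pd(dppf)Cl2 (3 mol %), aq K3PO4 (3 equiv), THF/DMF, 50 °C
Reagents that add atoms: none
Why: Anti-Markovnikov hydroboration of the terminal olefin with 9-BBN (the acetate is not reduced) followed by B-alkyl Suzuki–Miyaura coupling with the aryl bromide; the stereocenter is not involved.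

Step 6
Reactants: 13 (R)-12-(3,5-dimethoxyphenyl)dodecan-4-yl acetate
Product: 15 (R)-12-(2-formyl-3,5-dimethoxyphenyl)dodecan-4-yl acetate, via iminium salt 14 (not isolated)
Conditions: POCl3 (1.5 equiv), DMF, 0 → 60 °C; then H2O, rt
Reagents that add atoms: N,N-dimethylformamide, CN(C)C=O; water, O
Why: Vilsmeier–Haack formylation goes ortho to the alkyl chain and para to a methoxy group (the site between the two methoxy groups is more hindered), as with 3,5-dimethoxytoluene, and the iminium salt is hydrolysed on quench.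

Step 7
Reactants: 15 (R)-12-(2-formyl-3,5-dimethoxyphenyl)dodecan-4-yl acetate
Product: 16 2-[(R)-9-acetoxydodecyl]-4,6-dimethoxybenzoic acid
Conditions: NaClO2 (2 equiv), NaH2PO4 (3 equiv), 2-methylbut-2-ene (10 equiv), t-BuOH/H2O, 0 °C → rt
Reagents that add atoms: sodium chlorite, [Na+].[O-]Cl=O
Why: Pinnick oxidation converts the aldehyde into the acid without touching the acetate, with 2-methylbut-2-ene scavenging HOCl so the electron-rich ring is not chlorinated.

Step 8
Reactants: 16 2-[(R)-9-acetoxydodecyl]-4,6-dimethoxybenzoic acid, 7 butanal, 17 hepta-1,6-diene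
Product: 20 (R)-undec-10-en-4-yl 2-[(R)-9-acetoxydodecyl]-4,6-dimethoxybenzoate, via acyl bromide 18 (not isolated), via 1-bromobutyl ester 19 (not isolated)
Conditions: (COBr)2 (1.3 equiv), DMF (cat.), CH2Cl2, 0 °C → rt, evaporate; 7 (1.2 equiv), ZnBr2 (2 mol %), CH2Cl2, −10 °C → rt, evaporate; then NiBr2·glyme (10 mol %), (S,S)-Ph-BOX (12 mol %), 17 (5 equiv), (EtO)3SiH (2 equiv), K3PO4·H2O (2 equiv), DMA, 0 °C → rt
Reagents that add atoms: none
Why: Proposed new method: the α-acyloxybutyl radical formed when low-valent nickel abstracts bromine from 19 is planar and one oxygen removed from the hindered aryl ring, so it should be captured by the chiral alkylnickel species (from Ni–H addition to a diene terminus) and undergo C–C reductive elimination from trivalent nickel with the same ligand-controlled R sense as in step 4, both C–Br epimers converging and the distant acetate stereocenter having no influence; the closest known reaction type is the nickel hydride enantioconvergent hydroalkylation of terminal olefins with racemic 1-bromoalkyl esters of simple aliphatic and aromatic acids made from an aldehyde and an acyl bromide, and the untested element is the electron-rich 2,6-disubstituted aroyl group.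

Step 9
Reactants: 20 (R)-undec-10-en-4-yl 2-[(R)-9-acetoxydodecyl]-4,6-dimethoxybenzoate, 6 5-bromobenzene-1,3-diol
Product: 22 (R)-11-(3,5-dihydroxyphenyl)undecan-4-yl 2-[(R)-9-acetoxydodecyl]-4,6-dimethoxybenzoate, via B-alkyl-9-BBN 21 (not isolated)
Conditions: 9-BBN dimer (0.6 equiv), THF, 0 °C → rt; then 6 (1.3 equiv), Pd(OAc)2 (5 mol %), SPhos (10 mol %), aq K3PO4 (5 equiv), THF, 50 °C
Reagents that add atoms: none
Why: 9-BBN hydroborates the terminal olefin chemoselectively beside both esters, and the B-alkyl Suzuki–Miyaura coupling with SPhos-ligated palladium tolerates the free phenols of the aryl bromide when extra base is used, so ring B is joined without protecting groups.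

Step 10
Reactants: 22 (R)-11-(3,5-dihydroxyphenyl)undecan-4-yl 2-[(R)-9-acetoxydodecyl]-4,6-dimethoxybenzoate
Product: 24 5'-methoxy-integracin A, via aryloxydichloroborane 23 (not isolated)
Conditions: BCl3 (5 equiv), CH2Cl2, −78 → 0 °C; then H2O
Reagents that add atoms: none
Why: BCl3 bound to the ester carbonyl cleaves only the ortho methoxy group through a six-membered chelate (chelation-controlled demethylation), leaving the para methoxy group, the acetate, the benzoate and both stereocenters untouched.

## Compound list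

1 | resorcinol | Oc1cccc(O)c1 | starting material
2 | 1,3-dimethoxybenzene | COc1cccc(OC)c1 | intermediate
3 | 2-(3,5-dimethoxyphenyl)-4,4,5,5-tetramethyl-1,3,2-dioxaborolane | COc1cc(OC)cc(c1)B1OC(C)(C)C(C)(C)O1 | intermediate (not isolated)
4 | 1-bromo-3,5-dimethoxybenzene | COc1cc(Br)cc(OC)c1 | intermediate
5 | 1-bromo-3,5-bis(dibromoboryloxy)benzene | Brc1cc(OB(Br)Br)cc(OB(Br)Br)c1 | intermediate (not isolated)
6 | 5-bromobenzene-1,3-diol | Oc1cc(O)cc(Br)c1 | intermediate
7 | butanal | CCCC=O | starting material
8 | acetyl bromide | CC(Br)=O | starting material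
9 | octa-1,7-diene | C=CCCCCC=C | starting material
10 | 1-bromobutyl acetate (racemic) | CCCC(Br)OC(C)=O | intermediate (not isolated)
11 | (R)-dodec-11-en-4-yl acetate | CCC[C@H](CCCCCCC=C)OC(C)=O | intermediate
12 | (R)-12-(9-borabicyclo[3.3.1]nonan-9-yl)dodecan-4-yl acetate | CCC[C@H](CCCCCCCCB1C2CCCC1CCC2)OC(C)=O | intermediate (not isolated)
13 | (R)-12-(3,5-dimethoxyphenyl)dodecan-4-yl acetate | CCC[C@H](CCCCCCCCc1cc(OC)cc(OC)c1)OC(C)=O | intermediate
14 | N-{2-[(R)-9-acetoxydodecyl]-4,6-dimethoxybenzylidene}-N-methylmethanaminium dichlorophosphate | CCC[C@H](CCCCCCCCc1cc(OC)cc(OC)c1C=[N+](C)C)OC(C)=O.[O-]P(Cl)(Cl)=O | intermediate (not isolated)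
15 | (R)-12-(2-formyl-3,5-dimethoxyphenyl)dodecan-4-yl acetate | CCC[C@H](CCCCCCCCc1cc(OC)cc(OC)c1C=O)OC(C)=O | intermediate
16 | 2-[(R)-9-acetoxydodecyl]-4,6-dimethoxybenzoic acid | CCC[C@H](CCCCCCCCc1cc(OC)cc(OC)c1C(O)=O)OC(C)=O | intermediate
17 | hepta-1,6-diene | C=CCCCC=C | starting material
18 | 2-[(R)-9-acetoxydodecyl]-4,6-dimethoxybenzoyl bromide | CCC[C@H](CCCCCCCCc1cc(OC)cc(OC)c1C(Br)=O)OC(C)=O | intermediate (not isolated)
19 | 1-bromobutyl 2-[(R)-9-acetoxydodecyl]-4,6-dimethoxybenzoate (both epimers at the CHBr carbon) | CCC[C@H](CCCCCCCCc1cc(OC)cc(OC)c1C(=O)OC(Br)CCC)OC(C)=O | intermediate (not isolated)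
20 | (R)-undec-10-en-4-yl 2-[(R)-9-acetoxydodecyl]-4,6-dimethoxybenzoate | CCC[C@H](CCCCCCCCc1cc(OC)cc(OC)c1C(=O)O[C@H](CCC)CCCCCC=C)OC(C)=O | intermediate
21 | (R)-11-(9-borabicyclo[3.3.1]nonan-9-yl)undecan-4-yl 2-[(R)-9-acetoxydodecyl]-4,6-dimethoxybenzoate | CCC[C@H](CCCCCCCCc1cc(OC)cc(OC)c1C(=O)O[C@H](CCC)CCCCCCCB1C2CCCC1CCC2)OC(C)=O | intermediate (not isolated)
22 | (R)-11-(3,5-dihydroxyphenyl)undecan-4-yl 2-[(R)-9-acetoxydodecyl]-4,6-dimethoxybenzoate | CCC[C@H](CCCCCCCCc1cc(OC)cc(OC)c1C(=O)O[C@H](CCC)CCCCCCCc1cc(O)cc(O)c1)OC(C)=O | intermediate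
23 | (R)-11-[3,5-bis(dichloroboryloxy)phenyl]undecan-4-yl 2-[(R)-9-acetoxydodecyl]-6-(dichloroboryloxy)-4-methoxybenzoate | CCC[C@H](CCCCCCCCc1cc(OC)cc(OB(Cl)Cl)c1C(=O)O[C@H](CCC)CCCCCCCc1cc(OB(Cl)Cl)cc(OB(Cl)Cl)c1)OC(C)=O | intermediate (not isolated)
24 | 5'-methoxy-integracin A, (R)-11-(3,5-dihydroxyphenyl)undecan-4-yl 2-[(R)-9-acetoxydodecyl]-6-hydroxy-4-methoxybenzoate | CCC[C@H](CCCCCCCCc1cc(OC)cc(O)c1C(=O)O[C@H](CCC)CCCCCCCc1cc(O)cc(O)c1)OC(C)=O | target

## Step count and risks

Total step count: 10 (one-pot sequences counted as one step each).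
Longest linear sequence: 8 steps (1, 2, 5, 6, 7, 8, 9, 10).

**Most likely to fail: step 8.** The hindered, electron-rich aroyl group may slow formation of 19 or erode the stereocontrol of the nickel coupling. The fallback sets out from 10 and 17 and comes back at 20. Bromide 10 (made as in step 4) is coupled with diene 17 under the step 4 conditions, but with the mirror-image ligand, to give (S)-undec-10-en-4-yl acetate F1. Methanolysis with K2CO3 in MeOH gives (S)-undec-10-en-4-ol F2. Mitsunobu esterification of acid 16 with F2 (PPh3, DIAD, toluene, 0 °C → rt) forms the hindered ester with inversion and delivers 20.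

**Second: step 4.** Enantioselectivity with the small acetyl group, or over-reaction and isomerisation of the second olefin, may be inadequate. The fallback sets out from butanal 7 and comes back at 11. Corey–Chaykovsky epoxidation (Me3S+ I−, KOtBu, DMSO) gives racemic 2-propyloxirane F3. Jacobsen hydrolytic kinetic resolution, with the (salen)Co(OAc) complex of trivalent cobalt (the catalyst enantiomer that consumes the S epoxide) and 0.55 equiv H2O, leaves (R)-2-propyloxirane F4. Opening at the CH2 terminus with hept-6-en-1-ylmagnesium bromide F5 (from 7-bromohept-1-ene, BrCCCCCC=C, and Mg) and CuI (10 mol %) in THF at −30 °C gives (R)-dodec-11-en-4-ol F6 with the stereocenter untouched. Acetylation with Ac2O, pyridine and DMAP gives 11.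

**Third: step 9.** The phenoxide form of 6 may undergo oxidative addition too slowly or complicate transmetalation. The fallback sets out from 6 and comes back at 22. Silylation with TIPSCl and imidazole in DMF gives 5-bromo-1,3-bis(triisopropylsilyloxy)benzene F7. Coupling of borane 21 with F7 under the step 5 conditions gives (R)-11-[3,5-bis(triisopropylsilyloxy)phenyl]undecan-4-yl 2-[(R)-9-acetoxydodecyl]-4,6-dimethoxybenzoate F8. TBAF buffered with AcOH in THF at 0 °C removes both silyl groups and gives 22.

## Further compounds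

F1 | step 8 | (S)-undec-10-en-4-yl acetate | CCC[C@@H](CCCCCC=C)OC(C)=O
F2 | step 8 | (S)-undec-10-en-4-ol | CCC[C@@H](CCCCCC=C)O
F3 | step 4 | 2-propyloxirane (racemic) | CCCC1CO1
F4 | step 4 | (R)-2-propyloxirane | CCC[C@@H]1CO1
F5 | step 4 | hept-6-en-1-ylmagnesium bromide | C=CCCCCC[Mg]Br
F6 | step 4 | (R)-dodec-11-en-4-ol | CCC[C@H](CCCCCCC=C)O
F7 | step 9 | 5-bromo-1,3-bis(triisopropylsilyloxy)benzene | CC(C)[Si](Oc1cc(Br)cc(O[Si](C(C)C)(C(C)C)C(C)C)c1)(C(C)C)C(C)C
F8 | step 9 | (R)-11-[3,5-bis(triisopropylsilyloxy)phenyl]undecan-4-yl 2-[(R)-9-acetoxydodecyl]-4,6-dimethoxybenzoate | CCC[C@H](CCCCCCCCc1cc(OC)cc(OC)c1C(=O)O[C@H](CCC)CCCCCCCc1cc(O[Si](C(C)C)(C(C)C)C(C)C)cc(O[Si](C(C)C)(C(C)C)C(C)C)c1)OC(C)=O
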